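The ratio I watched was 1.17: the lifetime of first end groups in larch over that in maple, though larch carried 1.49 times the charge. Gas dissolves and turns first end groups into links.

| flask | first end groups | gas | remark | time |
|---|---|---|---|---|
| larch | 0.10 M | 5 mM (held) | the very flask that is asked about, followed so far |  |
| maple | 0.067 M | 5 mM (held) | run made earlier |  |
| flask | 0.10 M | 5.0 mM (held) |  | 4.0 min |

larch run (percent of the first end groups charged)

| time / s | links / % | first end groups / % |
|---|---|---|
| 15.0 | 9 | 82 |
| 30.0 | 22 | 70 |
| 50.0 | 36 | 51 |
| 60.0 | 42 | 46 |
| 80.0 | 51 | 34 |
| 90.0 | 56 | 30 |

maple run (percent of the first end groups charged)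

| time / min | links / % | first end groups / % |
|---|---|---|
| 0.250 | 11 | 83 |
| 0.333 | 19 | 75 |
| 0.667 | 35 | 57 |
| 1.00 | 48 | 40 |
| 1.50 | 64 | 24 |
| 3.00 | 87 | 6 |

(each reading ± 1.5 percentage points)

- at the start none of the gas is in solution

- ochre: doubling the saturation concentration of gas, all else as stated
- teal: doubling the transfer coefficient of the gas, all else as stated

- how much links there is at 4.0 min, in percent of the first end groups charged
- the change that raises the amount of links at 4.0 min, in percent of the first end groups charged most ("none" if none brings more than 2 percentage points) (ochre / teal / none)
- amount of links at 4.0 min, in percent of the first end groups charged, after teal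

First end groups fell nearly exponentially, so I read τ, the time for a fall by a factor e (a pseudo-first-order lifetime), from each last reading, and wrote τ = a + b·c/cL, with c the charge and cL the charge of larch:

τ(larch) = 74.8 s; τ(maple) = 64.0 s

b = 32.6 s; a = 42.1 s

Here b is the gas toll, the seconds of τ that the charge of larch adds, which I read as dissolved gas being drawn down, since τ was longer in larch than in maple; a is the part free of charge. The flask is larch followed on to t = 4.0 min, so I reckoned only the small remainder. The gap, what is neither first end groups nor links, was r = 1.17 times the first end groups at maple's last reading.

left = exp(−t/τ) = 4.03%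

links = 100% − left × (1 + r) = 91.3%

I took ochre to divide a and b both by 2, giving 99.6%, and teal to divide b alone, so τ = 58.4 s and links 96.4%; ochre was my choice.

The forecast gave 90%, ochre and 94% after teal, below my figure, holding that “Doubling the transfer coefficient only removes part of the resistance”.

The flask gave 91.5%, with ochre adding 6.8 percentage points, teal 2.9 points, and 94.4% after teal.

    first end groups + second end groups → links + released group (k = 4.40 /M/s)
    gas ⇌ second end groups, rate k2*(csat - [second end groups]) (kL = 0.270 /s)
    first end groups ⇌ dormant form (K = 0.307, k = 0.00442 /s)

The flask held 4.5% of first end groups at 4.00 min, a τ of 77.4 s. The same toll of 32.6 s, scaled to the neighbour with 0.17 M of first end groups, gives τ = 97.6 s and 8.55% left at 4.0 min; that neighbour held 8.0%. My gap ratio gives it 81.4% links, but its dormant form stood at 5.84% and its links at 86.1%.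

(The earlier runs and the new flask come from a simulation for substances that don't exist; scatter was added.)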